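**Plan**

- Labels: ring A is the benzene ring of the chromene (C4a to C8a), ring B the pyran ring (O1 to C4), ring C the phenol ring (C1′ to C6′, oxygen on C4′); the bridge is C5–Cα–Cβ–C1′.
- Retrosynthesis: ring C is taken back to a cyclohex-2-enone with C4′ as the ketone and cut at C1′–C6′ and C2′–C3′ into a chromenyl butanal and but-3-en-2-one. The butanal chain is cut at C5–Cα (aryl triflate plus alkylborane). The chromene is traced through its chroman-4-one to phloroglucinol and 3-methylbut-2-enoic acid (C4–C4a and O1–C2).
- Forward: ring B is closed on ring A first, O7 is prenylated, O5 is exchanged for the four-carbon chain, the chromanone becomes the chromene, and ring C is annulated and aromatised last.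
- Enabling feature: ring C carries only the bridge at C1′ and the oxygen at C4′, in a para relation. This is the pattern of a 4-alkylcyclohex-2-enone, so O4′ can travel as a ketone and never competes with O7. On ring A the hydrogen bond from O5–H to the C4 ketone leaves O7 as the only phenol that alkylates, and the ketone fixes where ring B is fused.
- Stereochemistry: the target has no stereocentre and is made as an achiral compound; the centres that appear on the way (C4 of 11 and 12, C1′ of 17 to 21) form racemic and are erased.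

Key step: step 8

**Step 1**
Reactants: 1 phloroglucinol (benzene-1,3,5-triol); 2 3-methylbut-2-enoic acid
Product: 4 5,7-dihydroxy-2,2-dimethylchroman-4-one, via aryl enone 3 (not isolated)
Conditions: MeSO3H, P2O5, 70 °C
Reagents that add atoms: none
Why: Friedel–Crafts acylation of the threefold-symmetrical triol gives aryl enone 3, whose ortho hydroxyl closes ring B by 6-endo-trig oxa-Michael addition to the β,β-dimethyl enone, and the symmetry of 1 allows only one regioisomer.

**Step 2**
Reactants: 4 5,7-dihydroxy-2,2-dimethylchroman-4-one; 5 1-bromo-3-methylbut-2-ene (prenyl bromide)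
Product: 6 5-hydroxy-2,2-dimethyl-7-(3-methylbut-2-enyloxy)chroman-4-one
Conditions: K2CO3, acetone, reflux
Reagents that add atoms: none
Why: Williamson etherification in which the O5 hydroxyl, locked in a hydrogen bond to the C4 ketone, is far less acidic and nucleophilic than O7–H, so one equivalent of the bromide with a weak base should alkylate O7 alone.

**Step 3**
Reactants: 6 5-hydroxy-2,2-dimethyl-7-(3-methylbut-2-enyloxy)chroman-4-one
Product: 7 2,2-dimethyl-7-(3-methylbut-2-enyloxy)-4-oxochroman-5-yl trifluoromethanesulfonate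
Conditions: Tf2O, pyridine, CH2Cl2, 0 °C
Reagents that add atoms: trifluoromethanesulfonic anhydride, O=S(=O)(OS(=O)(=O)C(F)(F)F)C(F)(F)F
Why: O-sulfonylation of the one remaining phenol, the usual way to turn the chelated 5-hydroxyl of a chromanone into a cross-coupling handle, under conditions to which the prenyl ether and the ketone are inert.

**Step 4**
Reactants: 7 2,2-dimethyl-7-(3-methylbut-2-enyloxy)-4-oxochroman-5-yl trifluoromethanesulfonate; 8 4,4-diethoxybut-1-ene
Product: 10 5-(4,4-diethoxybutyl)-2,2-dimethyl-7-(3-methylbut-2-enyloxy)chroman-4-one, via alkylborane 9 (not isolated)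
Conditions: 8, 9-BBN, THF, 0 °C to rt; then 7, PdCl2(dppf) (dppf = 1,1′-bis(diphenylphosphino)ferrocene), K3PO4, THF/DMF/H2O, 60 °C
Reagents that add atoms: none
Why: B-alkyl Suzuki–Miyaura coupling in which anti-Markovnikov hydroboration of the terminal alkene gives the primary alkylborane 9 (alkene in slight excess, so no B–H is left for the prenyl alkene), and the triflate ortho to the ketone adds readily to zerovalent palladium before base-assisted alkyl transfer and reductive elimination form C5–Cα.

**Step 5**
Reactants: 10 5-(4,4-diethoxybutyl)-2,2-dimethyl-7-(3-methylbut-2-enyloxy)chroman-4-one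
Product: 11 5-(4,4-diethoxybutyl)-2,2-dimethyl-7-(3-methylbut-2-enyloxy)chroman-4-ol (racemic)
Conditions: NaBH4, MeOH/THF, 0 °C
Reagents that add atoms: none
Why: Borohydride reduction of the aryl ketone, which leaves the acetal and the prenyl ether alone; the C4 carbinol centre forms as the racemate and is removed in step 6.

**Step 6**
Reactants: 11 5-(4,4-diethoxybutyl)-2,2-dimethyl-7-(3-methylbut-2-enyloxy)chroman-4-ol
Product: 13 5-(4,4-diethoxybutyl)-2,2-dimethyl-7-(3-methylbut-2-enyloxy)-2H-chromene, via mesylate 12 (not isolated)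
Conditions: MsCl, Et3N, CH2Cl2, 0 °C to rt
Reagents that add atoms: none
Why: O-mesylation followed by elimination under amine base (the benzylic C4–O bond ionises easily with O1 and O7 as donors, and only C3 carries β-hydrogens) should give the C3=C4 alkene of ring B without acid, so the acetal and the prenyl ether are spared.

**Step 7**
Reactants: 13 5-(4,4-diethoxybutyl)-2,2-dimethyl-7-(3-methylbut-2-enyloxy)-2H-chromene
Product: 14 4-[2,2-dimethyl-7-(3-methylbut-2-enyloxy)-2H-chromen-5-yl]butanal
Conditions: pyridinium p-toluenesulfonate, acetone/H2O, 55 °C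
Reagents that add atoms: water, O
Why: Acetal hydrolysis with a weak pyridinium acid, mild enough to leave the acid-sensitive chromene and the aryl prenyl ether untouched.

**Step 8**
Reactants: 14 4-[2,2-dimethyl-7-(3-methylbut-2-enyloxy)-2H-chromen-5-yl]butanal; 15 but-3-en-2-one
Product: 19 4-{2-[2,2-dimethyl-7-(3-methylbut-2-enyloxy)-2H-chromen-5-yl]ethyl}cyclohex-2-en-1-one (racemic), via pyrrolidine enamine 16 (not isolated), via keto aldehyde 17 (not isolated), via ketol 18 (not isolated)
Conditions: pyrrolidine, 4 Å molecular sieves, toluene, rt; then 15, 0 °C to rt; then AcOH, NaOAc, H2O, 80 °C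
Reagents that add atoms: none
Why: Pyrrolidine condenses with the aldehyde to the E-enamine 16, whose nucleophilic carbon C1′ adds to the terminal carbon C6′ of the enone (C1′–C6′); the buffered aqueous acetic acid then hydrolyses the iminium to keto aldehyde 17, the methyl ketone enolises towards C3′ and adds to the aldehyde carbon C2′ (C2′–C3′) to give ketol 18, and loss of water conjugates the new alkene with the C4′ ketone. The closest known reaction type is the Stork enamine variant of the Robinson annulation, which turns aldehydes with one α-substituent and but-3-en-2-one into 4-substituted cyclohex-2-enones. Ring C closes as a six-membered carbocycle by a 6-(enolendo)-exo-trig aldol addition. The only lasting new stereocentre, C1′, forms without control as the racemate and disappears in step 10, and the carbinol centre of 18 is lost on dehydration. The step needs a single conjugate addition at C1′ and closure through the methyl group: the enamine is used up by the first addition and its more hindered successor should react more slowly, while closure through the ketone methylene C5′ or from C1′ onto the ketone could only give four-membered rings, so the conjugated six-membered enone is the only accessible annulation product. The chromene alkene, the prenyl ether and the electron-rich ring A are inert to enamines, enones and acetate buffer.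

**Step 9**
Reactants: 19 4-{2-[2,2-dimethyl-7-(3-methylbut-2-enyloxy)-2H-chromen-5-yl]ethyl}cyclohex-2-en-1-one
Product: 21 trimethyl{[4-{2-[2,2-dimethyl-7-(3-methylbut-2-enyloxy)-2H-chromen-5-yl]ethyl}cyclohexa-1,5-dien-1-yl]oxy}silane (racemic), via lithium dienolate 20 (not isolated)
Conditions: LiN(iPr)2, THF, −78 °C; then Me3SiCl, −78 to 0 °C
Reagents that add atoms: chlorotrimethylsilane, C[Si](C)(C)Cl
Why: Kinetic deprotonation of the enone at the α′ carbon C5′ gives the cross-conjugated lithium dienolate 20, which the silyl chloride traps on oxygen (kinetic enolate silylation), no other site of 19 being acidic enough to compete at −78 °C.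

**Step 10**
Reactants: 21 trimethyl{[4-{2-[2,2-dimethyl-7-(3-methylbut-2-enyloxy)-2H-chromen-5-yl]ethyl}cyclohexa-1,5-dien-1-yl]oxy}silane
Product: 23 4-{2-[2,2-dimethyl-7-(3-methylbut-2-enyloxy)-2H-chromen-5-yl]ethyl}phenol (the target), via dienone 22 (not isolated)
Conditions: Pd(OAc)2 (1.1 equiv), MeCN, rt
Reagents that add atoms: none
Why: Saegusa–Ito oxidation in which divalent palladium takes the enolate from silicon at C5′, β-hydride elimination from C6′ gives the cross-conjugated dienone 22, and its C1′ hydrogen shifts to oxygen at once because the tautomer is the aromatic phenol.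

**Compound list**

1 | phloroglucinol (benzene-1,3,5-triol) | Oc1cc(O)cc(O)c1 | starting material
2 | 3-methylbut-2-enoic acid | CC(C)=CC(=O)O | starting material
3 | 3-methyl-1-(2,4,6-trihydroxyphenyl)but-2-en-1-one | CC(C)=CC(=O)c1c(O)cc(O)cc1O | intermediate (not isolated)
4 | 5,7-dihydroxy-2,2-dimethylchroman-4-one | CC1(C)CC(=O)c2c(O)cc(O)cc2O1 | intermediate
5 | 1-bromo-3-methylbut-2-ene | CC(C)=CCBr | starting material
6 | 5-hydroxy-2,2-dimethyl-7-(3-methylbut-2-enyloxy)chroman-4-one | CC(C)=CCOc1cc(O)c2C(=O)CC(C)(C)Oc2c1 | intermediate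
7 | 2,2-dimethyl-7-(3-methylbut-2-enyloxy)-4-oxochroman-5-yl trifluoromethanesulfonate | CC(C)=CCOc1cc(OS(=O)(=O)C(F)(F)F)c2C(=O)CC(C)(C)Oc2c1 | intermediate
8 | 4,4-diethoxybut-1-ene | C=CCC(OCC)OCC | starting material
9 | 9-(4,4-diethoxybutyl)-9-borabicyclo[3.3.1]nonane | CCOC(CCCB1C2CCCC1CCC2)OCC | intermediate (not isolated)
10 | 5-(4,4-diethoxybutyl)-2,2-dimethyl-7-(3-methylbut-2-enyloxy)chroman-4-one | CC(C)=CCOc1cc(CCCC(OCC)OCC)c2C(=O)CC(C)(C)Oc2c1 | intermediate
11 | 5-(4,4-diethoxybutyl)-2,2-dimethyl-7-(3-methylbut-2-enyloxy)chroman-4-ol (racemic) | CC(C)=CCOc1cc(CCCC(OCC)OCC)c2C(O)CC(C)(C)Oc2c1 | intermediate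
12 | 5-(4,4-diethoxybutyl)-2,2-dimethyl-7-(3-methylbut-2-enyloxy)chroman-4-yl methanesulfonate (racemic) | CC(C)=CCOc1cc(CCCC(OCC)OCC)c2C(OS(C)(=O)=O)CC(C)(C)Oc2c1 | intermediate (not isolated)
13 | 5-(4,4-diethoxybutyl)-2,2-dimethyl-7-(3-methylbut-2-enyloxy)-2H-chromene | CC(C)=CCOc1cc(CCCC(OCC)OCC)c2C=CC(C)(C)Oc2c1 | intermediate
14 | 4-[2,2-dimethyl-7-(3-methylbut-2-enyloxy)-2H-chromen-5-yl]butanal | CC(C)=CCOc1cc(CCCC=O)c2C=CC(C)(C)Oc2c1 | intermediate
15 | but-3-en-2-one | CC(=O)C=C | starting material
16 | 1-{(E)-4-[2,2-dimethyl-7-(3-methylbut-2-enyloxy)-2H-chromen-5-yl]but-1-enyl}pyrrolidine | CC(C)=CCOc1cc(CC/C=C/N2CCCC2)c2C=CC(C)(C)Oc2c1 | intermediate (not isolated)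
17 | 2-{2-[2,2-dimethyl-7-(3-methylbut-2-enyloxy)-2H-chromen-5-yl]ethyl}-5-oxohexanal (racemic) | CC(C)=CCOc1cc(CCC(C=O)CCC(C)=O)c2C=CC(C)(C)Oc2c1 | intermediate (not isolated)
18 | 4-{2-[2,2-dimethyl-7-(3-methylbut-2-enyloxy)-2H-chromen-5-yl]ethyl}-3-hydroxycyclohexan-1-one (racemic; both diastereomers) | CC(C)=CCOc1cc(CCC2CCC(=O)CC2O)c2C=CC(C)(C)Oc2c1 | intermediate (not isolated)
19 | 4-{2-[2,2-dimethyl-7-(3-methylbut-2-enyloxy)-2H-chromen-5-yl]ethyl}cyclohex-2-en-1-one (racemic) | CC(C)=CCOc1cc(CCC2C=CC(=O)CC2)c2C=CC(C)(C)Oc2c1 | intermediate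
20 | lithium 4-{2-[2,2-dimethyl-7-(3-methylbut-2-enyloxy)-2H-chromen-5-yl]ethyl}cyclohexa-1,5-dien-1-olate (racemic) | [Li+].CC(C)=CCOc1cc(CCC2C=CC([O-])=CC2)c2C=CC(C)(C)Oc2c1 | intermediate (not isolated)
21 | trimethyl{[4-{2-[2,2-dimethyl-7-(3-methylbut-2-enyloxy)-2H-chromen-5-yl]ethyl}cyclohexa-1,5-dien-1-yl]oxy}silane (racemic) | CC(C)=CCOc1cc(CCC2C=CC(O[Si](C)(C)C)=CC2)c2C=CC(C)(C)Oc2c1 | intermediate
22 | 4-{2-[2,2-dimethyl-7-(3-methylbut-2-enyloxy)-2H-chromen-5-yl]ethyl}cyclohexa-2,5-dien-1-one | CC(C)=CCOc1cc(CCC2C=CC(=O)C=C2)c2C=CC(C)(C)Oc2c1 | intermediate (not isolated)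
23 | 4-{2-[2,2-dimethyl-7-(3-methylbut-2-enyloxy)-2H-chromen-5-yl]ethyl}phenol | CC(C)=CCOc1cc(CCc2ccc(O)cc2)c2C=CC(C)(C)Oc2c1 | target

**Step count**

Total: 10 steps. Longest linear sequence: 10 steps (1 to 23); compounds 2, 5, 8 and 15 are bought and enter without steps of their own.

**Steps most likely to fail**

Step 8. The unbranched aldehyde may self-condense while the enamine is formed, a second conjugate addition may occur at C1′ once the enamine is regenerated, and the enone may polymerise; each of these would erode the annulation. The fallback forms C1′–C6′ by alkylation instead of conjugate addition and keeps the same aldol closure. It sets out from aldehyde 14. Condensation with tert-butylamine over molecular sieves should give the N-tert-butyl aldimine F1. LiN(iPr)2 in THF converts it into the lithium aza-enolate F2, which is alkylated once at C1′ by 2-(2-bromoethyl)-2-methyl-1,3-dioxolane to give the imine ketal F3. Pyridinium p-toluenesulfonate in wet acetone then cleaves the imine and the dioxolane to keto aldehyde 17, and KOH in methanol closes and dehydrates it through ketol 18. The fallback comes back to the route at enone 19.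

Step 10. The zerovalent palladium released by the oxidation may ionise the aryl prenyl ether and so strip the prenyl group, divalent palladium may be held up by the chromene alkene, and premature hydrolysis of the silyl ether would return the enone. The fallback is metal-free and sets out from enone 19, by way of the same lithium dienolate 20. Quenching 20 with PhSeCl at −78 °C should give the 6-(phenylselanyl)cyclohex-2-enone F4. H2O2 with pyridine in CH2Cl2 at 0 °C oxidises it to the selenoxide F5, which undergoes syn-elimination towards C6′ to dienone 22 and tautomerises. The fallback comes back to the route at the target 23.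

Step 4. The aqueous base may cleave the carbonyl-activated triflate at sulfur and return the phenol, it may open ring B by retro-oxa-Michael reaction, and slow alkyl transfer next to the ketone would favour β-hydride elimination and reduction of the arene. The fallback changes the order of events so that the coupling is run on the chromene, which has neither the activating carbonyl nor a base-labile ring B. It sets out from triflate 7. NaBH4 in methanol should give the 4-hydroxychroman-5-yl triflate F6. MsCl and Et3N convert it through the 4-mesyloxychroman-5-yl triflate F7 into the 2H-chromen-5-yl triflate F8. The B-alkyl Suzuki–Miyaura coupling of F8 with alkylborane 9 (PdCl2(dppf), K3PO4) then brings the fallback back to the route at chromene acetal 13.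

**Further compounds**

F1 | step 8 | N-tert-butyl-4-[2,2-dimethyl-7-(3-methylbut-2-enyloxy)-2H-chromen-5-yl]butan-1-imine | CC(C)=CCOc1cc(CCC/C=N/C(C)(C)C)c2C=CC(C)(C)Oc2c1
F2 | step 8 | lithium aza-enolate of F1 (lithium tert-butyl{(E)-4-[2,2-dimethyl-7-(3-methylbut-2-enyloxy)-2H-chromen-5-yl]but-1-enyl}amide) | [Li+].CC(C)=CCOc1cc(CC/C=C/[N-]C(C)(C)C)c2C=CC(C)(C)Oc2c1
F3 | step 8 | N-tert-butyl-2-{2-[2,2-dimethyl-7-(3-methylbut-2-enyloxy)-2H-chromen-5-yl]ethyl}-4-(2-methyl-1,3-dioxolan-2-yl)butan-1-imine (racemic) | CC(C)=CCOc1cc(CCC(CCC2(C)OCCO2)/C=N/C(C)(C)C)c2C=CC(C)(C)Oc2c1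
F4 | step 10 | 4-{2-[2,2-dimethyl-7-(3-methylbut-2-enyloxy)-2H-chromen-5-yl]ethyl}-6-(phenylselanyl)cyclohex-2-en-1-one (racemic; both diastereomers) | CC(C)=CCOc1cc(CCC2C=CC(=O)C([Se]c3ccccc3)C2)c2C=CC(C)(C)Oc2c1
F5 | step 10 | 4-{2-[2,2-dimethyl-7-(3-methylbut-2-enyloxy)-2H-chromen-5-yl]ethyl}-6-(phenylseleninyl)cyclohex-2-en-1-one | CC(C)=CCOc1cc(CCC2C=CC(=O)C([Se](=O)c3ccccc3)C2)c2C=CC(C)(C)Oc2c1
F6 | step 4 | 4-hydroxy-2,2-dimethyl-7-(3-methylbut-2-enyloxy)chroman-5-yl trifluoromethanesulfonate (racemic) | CC(C)=CCOc1cc(OS(=O)(=O)C(F)(F)F)c2C(O)CC(C)(C)Oc2c1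
F7 | step 4 | 2,2-dimethyl-4-(methylsulfonyloxy)-7-(3-methylbut-2-enyloxy)chroman-5-yl trifluoromethanesulfonate (racemic) | CC(C)=CCOc1cc(OS(=O)(=O)C(F)(F)F)c2C(OS(C)(=O)=O)CC(C)(C)Oc2c1
F8 | step 4 | 2,2-dimethyl-7-(3-methylbut-2-enyloxy)-2H-chromen-5-yl trifluoromethanesulfonate | CC(C)=CCOc1cc(OS(=O)(=O)C(F)(F)F)c2C=CC(C)(C)Oc2c1
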